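## The problem

The target, 24, is a trimeric acylphloroglucinol. A central ring A (C1 butanoyl; C2, C4 and C6 hydroxyls) is tied through C3 and C5 by two methylene bridges to two identical rings B, each a 3-butanoyl-2,4-dihydroxy-6-methoxy-5-methylphenyl unit. All eighteen ring carbons are substituted, there is no stereocentre, and a mirror plane through C1 and C4 of ring A makes the two arms equivalent, so the task is one of regiocontrol and oxygen differentiation, not stereocontrol. Seven phenols must end free while one oxygen on each ring B stays methylated, so every protecting group has to come off under conditions that spare an aryl methyl ether. The electron-rich diarylmethane bridges are prone to acid- or base-induced retro-Friedel–Crafts scission and scrambling, the free polyphenol oxidises easily in base, and the three enolisable butanoyl ketones would not survive the strong bases needed for carbon–carbon bond formation. Direct condensation of three phloroglucinol monomers with formaldehyde would give statistical oligomer mixtures for this unsymmetrical A/B pattern. The feature that opens a ring-forming route is the polarity pattern of ring A: C2(O)–C3–C4(O)–C5 is the dienol form of an α,γ-disubstituted β-keto ester carrying both bridges, and C1(butanoyl)–C6(O) is a two-carbon unit at the oxidation level of a β-alkoxy ynone, whose electrophilic carbon is the one that must bond to C5.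

## Retrosynthesis

**24 to 22.** The last bonds made are the two aryl–carbonyl bonds at C3 of each ring B, cut to the hexaphenol 22 and butanenitrile (Houben–Hoesch, via the bis(ketiminium) salt 23). This is preferred to carrying the ring B ketones from the start, because they would be enolised in the dianion and silylation chemistry that builds the chain. In 22 the only unsubstituted carbon of each ring B lies between two free hydroxyls and ring A is fully substituted and deactivated by its ketone, so there is no positional choice. The forward step must acylate once per ring and must not cleave the bridges.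

**22 to 21.** Four O–benzyl bonds and one O–isopropyl bond are cut. The C6 oxygen of ring A is carried as an isopropyl ether and not as the ethyl ether that commercial ethoxyacetylene would give. In the cyclisation product the other oxygen ortho to the ketone is a free phenol that captures boron first, so chelation-assisted cleavage of a primary alkyl ether at C6 cannot be relied on. A secondary alkyl ether is cleaved by BCl3 through an ionising pathway that needs no chelation and leaves methyl ethers intact. One BCl3 operation with a cation scavenger is therefore asked to remove all five groups.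

**21 to 12 + 19.** This is the key disconnection: the C1–C2 and C5–C6 bonds of ring A are cut. It divides the fully substituted ring into a four-carbon bis(silyloxy)diene 12 that carries both bridges and a two-carbon ynone 19 that carries the butanoyl group and the C6 oxygen; the two combine through cycloadduct 20. Compared with bridging a preformed butanoylphloroglucinol (two Friedel–Crafts alkylations by a cation that also attacks its own ring), this cut forms ring A already hexasubstituted from two halves of similar size. It also installs one of the three ketones without any acylation. The forward reaction must be regioselective, with the butanoyl carbon placed between the two oxygenated carbons.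

**12 to 10.** Two O–Si bonds are cut, through the mono silyl enol ether 11, back to the β-keto ester 10. This is the standard two-stage preparation of 1-alkoxy-1,3-bis(silyloxy)dienes. It asks only that the second deprotonation take place at the γ-methylene.

**10 to 9 + 7, and 9 to 8 + 7.** The two C–C bonds between the bridge carbons and the α and γ carbons of methyl acetoacetate 8 are cut. Both arms then come from one benzylic bromide 7, which uses the symmetry of the target, and the order γ then α follows the reactivity of the dianion and then the monoanion. The forward reactions are enolate SN2 alkylations under basic conditions, where the electron-rich benzylic halide cannot ionise and attack its own ring.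

**7 to 1.** Functional group changes lead from bromide 7 to alcohol 6 and aldehyde 5. The O–methyl and two O–benzyl bonds are cut to reach 4 and then 2,4,6-trihydroxy-3-methylbenzaldehyde 3, and the formyl C–C bond is cut (via iminium salt 2) to reach 2,4,6-trihydroxytoluene 1. The formyl group serves twice: it is the future bridge carbon, and by hydrogen bonding it marks the hydroxyl between itself and the methyl group as the last to be alkylated, which is the oxygen that must become the methyl ether.

**19 to 13 + 14 + 15.** The ynone is cut at the carbinol C–C bond and at the ynol ether, giving propan-2-ol 13, trichloroethene 14 and butanal 15. The route runs through dichlorovinyl ether 16, lithium alkoxyacetylide 17 and propargylic alcohol 18. This costs no more steps than the ethoxy series, because the alkoxyacetylide is generated and trapped in one flask.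

## Roads not taken

**Alternative 1:** Both rings B would be closed by a twofold Danheiser benzannulation. The ring-A-borne bis(cyclobutenone) A2 is heated with 1-methoxypropyne A3; each vinylketene adds the alkyne, the adduct opens and electrocyclises, and the C4–C5 and C6–C1 bonds of each ring B form to give the diphenol A1. Its merit is that the complete oxygen pattern of ring B (free phenol, silyl ether, methyl ether) is written into the annulation with predictable regiochemistry. In that respect it is better than the chosen plan, which depends on a selectivity-controlled dibenzylation. Its weak points are these: A2 already needs ring A with both bridges attached, so the bridging problem is only moved; 2-substituted 3-silyloxycyclobutenones are laborious; and A1 contains none of the three ketones. Three acylations would follow, one of them between two benzyloxy groups on ring A, before deprotection. The chosen plan sets against this a ring A formed with its ketone in place and an endgame of two steps.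

**Alternative 2:** No ring is formed. The three aryl–carbonyl bonds are made at once by carbonylative Negishi coupling of the triiodide A5 with propylzinc bromide A6 under a palladium catalyst bearing a bulky N-heterocyclic carbene, giving the hepta-O-benzyl ether A4, and hydrogenolysis finishes the synthesis. This road has the gentlest endgame of all: no Friedel–Crafts chemistry on a bridged polyphenol and a neutral final deprotection. There it is better than the chosen plan, whose last two steps are acidic. Against it, every C–I bond lies between two ortho benzyloxy groups in a hexasubstituted ring, where direct coupling without carbon monoxide insertion and reduction compete. The coupling must succeed three times on one molecule. The whole trimeric skeleton of A5 must also first be assembled by conventional bridging, which is the step that lacks selectivity. The chosen plan answers the assembly question with a ring synthesis and accepts two late acylations at the most activated positions as the price.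

**Alternative 3:** This is the mirror image of the chosen plan. Rings B are formed by a double Diels–Alder aromatisation of the bis(vinylketene acetal) A8 with two equivalents of 1-ethoxyhex-1-yn-3-one A9, giving A7. It is better in acyl economy, since two of the three ketones arrive with the ring-forming step and only ring A remains to be acylated. It is weaker in three ways. The least precedented step must work twice on the same molecule. A8 requires a doubly benzylic, trialkoxy-activated ring A bis-electrophile that is more labile than bromide 7. And each ethoxy group of A7 sits ortho to a ketone whose other ortho oxygen is a free phenol, the same deprotection problem that led to the isopropyl ether here. The remaining acylation of ring A would also fall between two benzyloxy groups in the presence of two ketones. The chosen plan runs the uncertain cycloaddition once, on a diene made by two ordinary enolate alkylations.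

Key step: step 12

Remark on the chemistry: salts of numbered compounds formed by deprotonation in the flask (enolates, phenoxides, boron phenoxides) are treated as the parent compound and carry no number; the enol ether geometries of 11 and 12 are drawn as one isomer and are lost on aromatisation.

## Route

Step 1
Reactants: 1 2,4,6-trihydroxytoluene
Product: 3 2,4,6-trihydroxy-3-methylbenzaldehyde, via aryl iminium chloride 2 (not isolated)
Conditions: POCl3, DMF, EtOAc, 0 → 20 °C; then H2O, 60 °C
Reagents that add atoms: N,N-dimethylformamide CN(C)C=O; water O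
Why: Vilsmeier–Haack formylation of a phloroglucinol; the two free ring positions are equivalent by symmetry and the iminium group of 2 deactivates the ring against a second attack.

Step 2
Reactants: 3 2,4,6-trihydroxy-3-methylbenzaldehyde
Product: 4 4,6-bis(benzyloxy)-2-hydroxy-3-methylbenzaldehyde
Conditions: BnBr (2.1 equiv), K2CO3, DMF, 20 °C
Reagents that add atoms: benzyl bromide BrCc1ccccc1
Why: Williamson etherification; the para hydroxyl is the most acidic and is not chelated, the ortho hydroxyl flanked by hydrogen reacts next, and the hydroxyl between formyl and methyl should remain as the hindered, hydrogen-bonded phenol, as is usual for C-methylated phloroglucinol carbonyl compounds.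

Step 3
Reactants: 4 4,6-bis(benzyloxy)-2-hydroxy-3-methylbenzaldehyde
Product: 5 4,6-bis(benzyloxy)-2-methoxy-3-methylbenzaldehyde
Conditions: MeI, K2CO3, DMF, 50 °C
Reagents that add atoms: iodomethane CI
Why: Williamson methylation of the remaining chelated ortho-hydroxyl, which needs only excess reagent and mild heating.

Step 4
Reactants: 5 4,6-bis(benzyloxy)-2-methoxy-3-methylbenzaldehyde
Product: 6 [4,6-bis(benzyloxy)-2-methoxy-3-methylphenyl]methanol
Conditions: NaBH4, THF–MeOH, 0 °C
Reagents that add atoms: none
Why: Borohydride reduction of an aryl aldehyde; no other reducible group is present.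

Step 5
Reactants: 6 [4,6-bis(benzyloxy)-2-methoxy-3-methylphenyl]methanol
Product: 7 1,5-bis(benzyloxy)-2-(bromomethyl)-3-methoxy-4-methylbenzene
Conditions: CBr4, PPh3, CH2Cl2, 0 °C; filtered cold and used at once
Reagents that add atoms: tetrabromomethane BrC(Br)(Br)Br
Why: Appel bromination under neutral conditions, chosen so that the trialkoxybenzyl cation, which would attack the one free position of another ring, is not generated by acid.

Step 6
Reactants: 8 methyl acetoacetate; 7 1,5-bis(benzyloxy)-2-(bromomethyl)-3-methoxy-4-methylbenzene
Product: 9 methyl 5-[4,6-bis(benzyloxy)-2-methoxy-3-methylphenyl]-3-oxopentanoate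
Conditions: NaH, THF, 0 °C; n-BuLi, 0 °C; then 7, −78 → 0 °C
Reagents that add atoms: none
Why: Weiler dianion alkylation; the more basic γ-carbanion of the acetoacetate dianion reacts with the benzylic bromide by SN2 and the resulting monoanion is inert at this temperature.

Step 7
Reactants: 9 methyl 5-[4,6-bis(benzyloxy)-2-methoxy-3-methylphenyl]-3-oxopentanoate; 7 1,5-bis(benzyloxy)-2-(bromomethyl)-3-methoxy-4-methylbenzene
Product: 10 methyl 2-{[4,6-bis(benzyloxy)-2-methoxy-3-methylphenyl]methyl}-5-[4,6-bis(benzyloxy)-2-methoxy-3-methylphenyl]-3-oxopentanoate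
Conditions: NaH, THF, 0 °C; then 7, 0 → 20 °C
Reagents that add atoms: none
Why: α-Alkylation of a β-keto ester sodium enolate by SN2; a second alkylation at the now tertiary carbon is sterically retarded, and the new stereocentre is formed racemic and erased in step 8.

Step 8
Reactants: 10 methyl 2-{[4,6-bis(benzyloxy)-2-methoxy-3-methylphenyl]methyl}-5-[4,6-bis(benzyloxy)-2-methoxy-3-methylphenyl]-3-oxopentanoate
Product: 11 methyl (2Z)-2-{[4,6-bis(benzyloxy)-2-methoxy-3-methylphenyl]methyl}-5-[4,6-bis(benzyloxy)-2-methoxy-3-methylphenyl]-3-(trimethylsilyloxy)pent-2-enoate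
Conditions: Me3SiCl, Et3N, toluene, 20 °C
Reagents that add atoms: chlorotrimethylsilane C[Si](C)(C)Cl
Why: O-silylation of the enol between the two carbonyl groups, the first stage of the standard preparation of 1,3-bis(silyloxy)dienes from β-keto esters.

Step 9
Reactants: 11 methyl (2Z)-2-{[4,6-bis(benzyloxy)-2-methoxy-3-methylphenyl]methyl}-5-[4,6-bis(benzyloxy)-2-methoxy-3-methylphenyl]-3-(trimethylsilyloxy)pent-2-enoate
Product: 12 (1Z,3Z)-1-methoxy-2-{[4,6-bis(benzyloxy)-2-methoxy-3-methylphenyl]methyl}-5-[4,6-bis(benzyloxy)-2-methoxy-3-methylphenyl]-1,3-bis(trimethylsilyloxy)penta-1,3-diene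
Conditions: LiN(iPr)2, THF, −78 °C; Me3SiCl, −78 → 20 °C; non-aqueous work-up, used crude
Reagents that add atoms: chlorotrimethylsilane C[Si](C)(C)Cl
Why: γ-Deprotonation of the β-silyloxy enoate gives the ester dienolate, which is silylated on oxygen (second stage of the bis(silyloxy)diene preparation); the amide base normally gives the terminal enol ether with its substituent outward.

Step 10
Reactants: 13 propan-2-ol; 14 trichloroethene; 15 butanal
Product: 18 rac-1-(propan-2-yloxy)hex-1-yn-3-ol, via dichlorovinyl ether 16 (not isolated), via lithium alkoxyacetylide 17 (not isolated)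
Conditions: KH, THF, 0 °C; Cl2C=CHCl, −50 → 20 °C; n-BuLi (2.2 equiv), −78 → −40 °C; PrCHO, −78 °C; aq. NaHCO3
Reagents that add atoms: none
Why: Greene ynol ether synthesis: the alkoxide adds to dichloroacetylene formed in situ, n-BuLi then effects elimination and chlorine–lithium exchange to the alkoxyacetylide, which adds to the aldehyde; the mildly basic work-up avoids Meyer–Schuster rearrangement, and the racemic carbinol centre is removed in step 11.

Step 11
Reactants: 18 rac-1-(propan-2-yloxy)hex-1-yn-3-ol
Product: 19 1-(propan-2-yloxy)hex-1-yn-3-one
Conditions: MnO2 (activated), CH2Cl2, 20 °C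
Reagents that add atoms: none
Why: Oxidation of a propargylic alcohol with MnO2 under neutral, anhydrous conditions that neither hydrate nor rearrange the ynol ether.

Step 12
Reactants: 12 (1Z,3Z)-1-methoxy-2-{[4,6-bis(benzyloxy)-2-methoxy-3-methylphenyl]methyl}-5-[4,6-bis(benzyloxy)-2-methoxy-3-methylphenyl]-1,3-bis(trimethylsilyloxy)penta-1,3-diene; 19 1-(propan-2-yloxy)hex-1-yn-3-one
Product: 21 1-[3,5-bis({4,6-bis(benzyloxy)-2-methoxy-3-methylphenyl}methyl)-2,4-dihydroxy-6-(propan-2-yloxy)phenyl]butan-1-one, via cyclohexadiene cycloadduct 20 (not isolated)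
Conditions: 19 (1.5 equiv), toluene (concentrated), 20 → 60 °C; then 1 M HCl, THF, 0 °C
Reagents that add atoms: none
Why: Diels–Alder benzannulation of a 1-methoxy-1,3-bis(silyloxy)diene with an acetylenic ketone; the closest known reaction type is the cycloaddition–aromatisation of such dienes with alkynoates and ynones to 2,4-dihydroxyaryl carbonyl compounds. The diene is most nucleophilic at its terminus remote from the ketene acetal (future ring A C5) and the push–pull ynone is most electrophilic at its alkoxy-bearing carbon (future C6), so a strongly asynchronous, possibly stepwise (4+2) addition forms C5–C6 first and then C1–C2 between the ketene acetal carbon and the carbon α to the ketone. Ring A thus closes as a six-membered carbocycle by intermolecular (4+2) cycloaddition to give cyclohexa-1,4-diene 20. The mixed methyl silyl ketal carbon of 20 (C2) then loses methanol, thermally by 1,4-elimination with the hydrogen on C5 or through the hemiketal during the acidic work-up, which also cleaves both silyl ethers and leaves the chelated resorcinol 21. The two sp3 centres of 20 are transient and disappear on aromatisation, so no stereocontrol is needed. The selectivity that matters is regiochemical, butanoyl between two oxygenated carbons, and it is secured by the matched polarisation of the two partners. The competing (3+3) closure through the central diene carbon cannot lead to an arene because that carbon carries a benzylic substituent, and the outward (Z) geometry of the terminal enol ether keeps its substituent out of the s-cis diene cavity.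

Step 13
Reactants: 21 1-[3,5-bis({4,6-bis(benzyloxy)-2-methoxy-3-methylphenyl}methyl)-2,4-dihydroxy-6-(propan-2-yloxy)phenyl]butan-1-one
Product: 22 1-{3,5-bis[(4,6-dihydroxy-2-methoxy-3-methylphenyl)methyl]-2,4,6-trihydroxyphenyl}butan-1-one
Conditions: BCl3, C6HMe5, CH2Cl2, −78 → 0 °C; MeOH, then H2O
Reagents that add atoms: none
Why: Lewis-acid ether cleavage: BCl3 ionises benzyl and secondary alkyl aryl ethers at low temperature while unchelated aryl methyl ethers are left, and pentamethylbenzene traps the benzyl cations before they can alkylate the free position of ring B.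

Step 14
Reactants: 22 1-{3,5-bis[(4,6-dihydroxy-2-methoxy-3-methylphenyl)methyl]-2,4,6-trihydroxyphenyl}butan-1-one
Product: 24 1-{3,5-bis[(3-butanoyl-2,4-dihydroxy-6-methoxy-5-methylphenyl)methyl]-2,4,6-trihydroxyphenyl}butan-1-one, via bis(ketiminium) dichloride 23 (not isolated)
Conditions: PrCN, ZnCl2, HCl (g), Et2O, 0 °C; then H2O, 80 °C
Reagents that add atoms: butanenitrile CCCC#N; water O
Why: Twofold Houben–Hoesch acylation; each ring B has one free carbon between two hydroxyls, the ketiminium group stops further reaction on that ring, ring A is fully substituted, and hydrolysis of 23 releases the two ketones.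

## Compound list

1 | 2,4,6-trihydroxytoluene | Cc1c(O)cc(O)cc1O | starting material
2 | N-methyl-N-[(2,4,6-trihydroxy-3-methylphenyl)methylidene]methanaminium chloride | C[N+](C)=Cc1c(O)cc(O)c(C)c1O.[Cl-] | intermediate
3 | 2,4,6-trihydroxy-3-methylbenzaldehyde | O=Cc1c(O)cc(O)c(C)c1O | intermediate
4 | 4,6-bis(benzyloxy)-2-hydroxy-3-methylbenzaldehyde | O=Cc1c(OCc2ccccc2)cc(OCc2ccccc2)c(C)c1O | intermediate
5 | 4,6-bis(benzyloxy)-2-methoxy-3-methylbenzaldehyde | O=Cc1c(OCc2ccccc2)cc(OCc2ccccc2)c(C)c1OC | intermediate
6 | [4,6-bis(benzyloxy)-2-methoxy-3-methylphenyl]methanol | OCc1c(OCc2ccccc2)cc(OCc2ccccc2)c(C)c1OC | intermediate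
7 | 1,5-bis(benzyloxy)-2-(bromomethyl)-3-methoxy-4-methylbenzene | BrCc1c(OCc2ccccc2)cc(OCc2ccccc2)c(C)c1OC | intermediate
8 | methyl acetoacetate (methyl 3-oxobutanoate) | COC(=O)CC(C)=O | starting material
9 | methyl 5-[4,6-bis(benzyloxy)-2-methoxy-3-methylphenyl]-3-oxopentanoate | COC(=O)CC(=O)CCc1c(OCc2ccccc2)cc(OCc2ccccc2)c(C)c1OC | intermediate
10 | methyl 2-{[4,6-bis(benzyloxy)-2-methoxy-3-methylphenyl]methyl}-5-[4,6-bis(benzyloxy)-2-methoxy-3-methylphenyl]-3-oxopentanoate (racemic) | COC(=O)C(Cc1c(OCc2ccccc2)cc(OCc2ccccc2)c(C)c1OC)C(=O)CCc1c(OCc2ccccc2)cc(OCc2ccccc2)c(C)c1OC | intermediate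
11 | methyl (2Z)-2-{[4,6-bis(benzyloxy)-2-methoxy-3-methylphenyl]methyl}-5-[4,6-bis(benzyloxy)-2-methoxy-3-methylphenyl]-3-(trimethylsilyloxy)pent-2-enoate (drawn as the Z isomer) | COC(=O)/C(Cc1c(OCc2ccccc2)cc(OCc2ccccc2)c(C)c1OC)=C(\O[Si](C)(C)C)CCc1c(OCc2ccccc2)cc(OCc2ccccc2)c(C)c1OC | intermediate
12 | (1Z,3Z)-1-methoxy-2-{[4,6-bis(benzyloxy)-2-methoxy-3-methylphenyl]methyl}-5-[4,6-bis(benzyloxy)-2-methoxy-3-methylphenyl]-1,3-bis(trimethylsilyloxy)penta-1,3-diene (drawn as one double-bond isomer) | CO/C(O[Si](C)(C)C)=C(Cc1c(OCc2ccccc2)cc(OCc2ccccc2)c(C)c1OC)/C(O[Si](C)(C)C)=C/Cc1c(OCc2ccccc2)cc(OCc2ccccc2)c(C)c1OC | intermediate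
13 | propan-2-ol | CC(C)O | starting material
14 | trichloroethene | ClC=C(Cl)Cl | starting material
15 | butanal | CCCC=O | starting material
16 | (E)-1,2-dichloro-1-(propan-2-yloxy)ethene | Cl/C=C(/Cl)OC(C)C | intermediate
17 | lithium 2-(propan-2-yloxy)ethynide | [Li]C#COC(C)C | intermediate
18 | rac-1-(propan-2-yloxy)hex-1-yn-3-ol | CCCC(O)C#COC(C)C | intermediate
19 | 1-(propan-2-yloxy)hex-1-yn-3-one | CCCC(=O)C#COC(C)C | intermediate
20 | 1-[3,5-bis({4,6-bis(benzyloxy)-2-methoxy-3-methylphenyl}methyl)-6-methoxy-2-(propan-2-yloxy)-4,6-bis(trimethylsilyloxy)cyclohexa-1,4-dien-1-yl]butan-1-one (mixture of diastereomers) | CCCC(=O)C1=C(OC(C)C)C(Cc2c(OCc3ccccc3)cc(OCc3ccccc3)c(C)c2OC)C(O[Si](C)(C)C)=C(Cc2c(OCc3ccccc3)cc(OCc3ccccc3)c(C)c2OC)C1(OC)O[Si](C)(C)C | intermediate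
21 | 1-[3,5-bis({4,6-bis(benzyloxy)-2-methoxy-3-methylphenyl}methyl)-2,4-dihydroxy-6-(propan-2-yloxy)phenyl]butan-1-one | CCCC(=O)c1c(O)c(Cc2c(OCc3ccccc3)cc(OCc3ccccc3)c(C)c2OC)c(O)c(Cc2c(OCc3ccccc3)cc(OCc3ccccc3)c(C)c2OC)c1OC(C)C | intermediate
22 | 1-{3,5-bis[(4,6-dihydroxy-2-methoxy-3-methylphenyl)methyl]-2,4,6-trihydroxyphenyl}butan-1-one | CCCC(=O)c1c(O)c(Cc2c(O)cc(O)c(C)c2OC)c(O)c(Cc2c(O)cc(O)c(C)c2OC)c1O | intermediate
23 | 1-{3,5-bis[(2,4-dihydroxy-3-(1-iminiobutyl)-6-methoxy-5-methylphenyl)methyl]-2,4,6-trihydroxyphenyl}butan-1-one dichloride | CCCC(=O)c1c(O)c(Cc2c(O)c(C(=[NH2+])CCC)c(O)c(C)c2OC)c(O)c(Cc2c(O)c(C(=[NH2+])CCC)c(O)c(C)c2OC)c1O.[Cl-].[Cl-] | intermediate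
24 | 1-{3,5-bis[(3-butanoyl-2,4-dihydroxy-6-methoxy-5-methylphenyl)methyl]-2,4,6-trihydroxyphenyl}butan-1-one | CCCC(=O)c1c(O)c(Cc2c(O)c(C(=O)CCC)c(O)c(C)c2OC)c(O)c(Cc2c(O)c(C(=O)CCC)c(O)c(C)c2OC)c1O | target

## Step count and risks

Total step count: 14. Longest linear sequence: 12 steps (steps 1–9 and 12–14); steps 10–11 form the short ynone branch.

**Step 12 (key step).** A push–pull ynone is a weaker dienophile than a simple ynone. The reaction may stop after the first bond as an open-chain Michael adduct that then closes through oxygen to a 4-pyranone, or the ynol ether may fragment by retro-ene loss of propene if the temperature has to be raised. Hydrolysis of the diene before it reacts is a further loss. Fallback: setting out from 12 and 19, a Lewis-acid-promoted Mukaiyama–Michael addition (catalytic Me3SiOTf, CH2Cl2, −78 °C, aqueous work-up) would form the C5–C6 bond at low temperature. It would give the open-chain methyl 2,4-bis{[4,6-bis(benzyloxy)-2-methoxy-3-methylphenyl]methyl}-3,7-dioxo-5-(propan-2-yloxy)dec-5-enoate F1. A separate base-mediated vinylogous Claisen cyclisation (NaOMe, MeOH) would then form the C1–C2 bond with loss of methanol. Competing aldol closure is reversible whereas aromatisation is not, and the sequence comes back to the route at 21.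

**Step 5 (and the alkylations 6 and 7 that depend on it).** The trialkoxybenzyl bromide may ionise on concentration or on any adsorbent and alkylate the free position of a second molecule, so that oligomerisation outruns enolate alkylation. Fallback: setting out from aldehyde 5 and 8, aldol addition of the acetoacetate dianion to 5 would give methyl 5-[4,6-bis(benzyloxy)-2-methoxy-3-methylphenyl]-5-hydroxy-3-oxopentanoate F2. Its electron-rich benzylic hydroxyl is removed by ionic hydrogenation (Et3SiH, CF3CO2H, CH2Cl2, −20 °C), coming back at 9. The second arm is then attached by Knoevenagel condensation of 9 with 5 (piperidinium acetate) to methyl 2-{[4,6-bis(benzyloxy)-2-methoxy-3-methylphenyl]methylidene}-5-[4,6-bis(benzyloxy)-2-methoxy-3-methylphenyl]-3-oxopentanoate F3, followed by conjugate reduction with a Hantzsch ester, coming back at 10.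

**Step 2.** Benzylation may be unselective between the two ortho hydroxyls, or may occur on ring carbon, which would misplace the future methyl ether. Fallback: setting out from 3, exhaustive benzylation (BnBr, K2CO3, DMF, 60 °C) would give 2,4,6-tris(benzyloxy)-3-methylbenzaldehyde F4. Chelation-controlled mono-debenzylation with MgBr2·OEt2 (toluene–Et2O, reflux) is then expected to remove the ortho ether wedged between formyl and methyl, which is twisted out of conjugation and the most Lewis basic, and to come back at 4.

**Step 13.** Benzyl cations may escape the scavenger and alkylate the free carbon of ring B, and prolonged exposure may begin to cleave the ring B methyl ethers or protonate the bridges. Fallback: setting out from 21, the benzyl ethers are first removed by hydrogenolysis (H2, Pd/C, EtOAc), which generates no cation, to give 1-{3,5-bis[(4,6-dihydroxy-2-methoxy-3-methylphenyl)methyl]-2,4-dihydroxy-6-(propan-2-yloxy)phenyl}butan-1-one F5. The isopropyl ether alone is then cleaved with BCl3 (CH2Cl2, 0 °C), coming back at 22.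

**Step 14.** HCl and hot aqueous hydrolysis may cause ipso-protonation and scission or scrambling of the methylene bridges, and the second acylation may lag behind the first. Fallback: setting out from 21, the rings B are acylated while still protected, with the mixed anhydride from butanoic acid and trifluoroacetic anhydride (CH2Cl2, 20 °C; brief K2CO3–MeOH treatment to cleave any phenolic esters on ring A). This gives 1-[3,5-bis({2,4-bis(benzyloxy)-3-butanoyl-6-methoxy-5-methylphenyl}methyl)-2,4-dihydroxy-6-(propan-2-yloxy)phenyl]butan-1-one F6. The BCl3–pentamethylbenzene deprotection of step 13 is then the final operation and comes back at 24; the ring B methyl ethers are para to the new ketones and so are not activated for cleavage.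

## Further compounds

F1 | step 12 | methyl 2,4-bis{[4,6-bis(benzyloxy)-2-methoxy-3-methylphenyl]methyl}-3,7-dioxo-5-(propan-2-yloxy)dec-5-enoate (mixture of stereoisomers) | COC(=O)C(Cc1c(OCc2ccccc2)cc(OCc2ccccc2)c(C)c1OC)C(=O)C(Cc1c(OCc2ccccc2)cc(OCc2ccccc2)c(C)c1OC)C(OC(C)C)=CC(=O)CCC
F2 | step 5 | methyl 5-[4,6-bis(benzyloxy)-2-methoxy-3-methylphenyl]-5-hydroxy-3-oxopentanoate (racemic) | COC(=O)CC(=O)CC(O)c1c(OCc2ccccc2)cc(OCc2ccccc2)c(C)c1OC
F3 | step 5 | methyl 2-{[4,6-bis(benzyloxy)-2-methoxy-3-methylphenyl]methylidene}-5-[4,6-bis(benzyloxy)-2-methoxy-3-methylphenyl]-3-oxopentanoate (E/Z mixture) | COC(=O)C(=Cc1c(OCc2ccccc2)cc(OCc2ccccc2)c(C)c1OC)C(=O)CCc1c(OCc2ccccc2)cc(OCc2ccccc2)c(C)c1OC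
F4 | step 2 | 2,4,6-tris(benzyloxy)-3-methylbenzaldehyde | O=Cc1c(OCc2ccccc2)cc(OCc2ccccc2)c(C)c1OCc1ccccc1
F5 | step 13 | 1-{3,5-bis[(4,6-dihydroxy-2-methoxy-3-methylphenyl)methyl]-2,4-dihydroxy-6-(propan-2-yloxy)phenyl}butan-1-one | CCCC(=O)c1c(O)c(Cc2c(O)cc(O)c(C)c2OC)c(O)c(Cc2c(O)cc(O)c(C)c2OC)c1OC(C)C
F6 | step 14 | 1-[3,5-bis({2,4-bis(benzyloxy)-3-butanoyl-6-methoxy-5-methylphenyl}methyl)-2,4-dihydroxy-6-(propan-2-yloxy)phenyl]butan-1-one | CCCC(=O)c1c(O)c(Cc2c(OCc3ccccc3)c(C(=O)CCC)c(OCc3ccccc3)c(C)c2OC)c(O)c(Cc2c(OCc3ccccc3)c(C(=O)CCC)c(OCc3ccccc3)c(C)c2OC)c1OC(C)C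
A1 | alternative 1 | 1,3,5-tris(benzyloxy)-2,4-bis{[4-hydroxy-2-methoxy-3-methyl-6-(triisopropylsilyloxy)phenyl]methyl}benzene | c1ccccc1COc1cc(OCc2ccccc2)c(Cc2c(O[Si](C(C)C)(C(C)C)C(C)C)cc(O)c(C)c2OC)c(OCc2ccccc2)c1Cc1c(O[Si](C(C)C)(C(C)C)C(C)C)cc(O)c(C)c1OC
A2 | alternative 1 | 2,2'-{[2,4,6-tris(benzyloxy)-1,3-phenylene]bis(methylene)}bis[3-(triisopropylsilyloxy)cyclobut-2-en-1-one] | O=C1CC(O[Si](C(C)C)(C(C)C)C(C)C)=C1Cc1c(OCc2ccccc2)cc(OCc2ccccc2)c(CC2=C(O[Si](C(C)C)(C(C)C)C(C)C)CC2=O)c1OCc1ccccc1
A3 | alternative 1 | 1-methoxyprop-1-yne | COC#CC
A4 | alternative 2 | 1-[2,4,6-tris(benzyloxy)-3,5-bis({2,4-bis(benzyloxy)-3-butanoyl-6-methoxy-5-methylphenyl}methyl)phenyl]butan-1-one (hepta-O-benzyl ether of the target) | CCCC(=O)c1c(OCc2ccccc2)c(Cc2c(OCc3ccccc3)c(C(=O)CCC)c(OCc3ccccc3)c(C)c2OC)c(OCc2ccccc2)c(Cc2c(OCc3ccccc3)c(C(=O)CCC)c(OCc3ccccc3)c(C)c2OC)c1OCc1ccccc1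
A5 | alternative 2 | 1,3,5-tris(benzyloxy)-2-iodo-4,6-bis{[2,4-bis(benzyloxy)-3-iodo-6-methoxy-5-methylphenyl]methyl}benzene | Ic1c(OCc2ccccc2)c(Cc2c(OCc3ccccc3)c(I)c(OCc3ccccc3)c(C)c2OC)c(OCc2ccccc2)c(Cc2c(OCc3ccccc3)c(I)c(OCc3ccccc3)c(C)c2OC)c1OCc1ccccc1
A6 | alternative 2 | propylzinc bromide | CCC[Zn]Br
A7 | alternative 3 | 1,3,5-tris(benzyloxy)-2,4-bis[(3-butanoyl-2-ethoxy-4-hydroxy-6-methoxy-5-methylphenyl)methyl]benzene | c1ccccc1COc1cc(OCc2ccccc2)c(Cc2c(OCC)c(C(=O)CCC)c(O)c(C)c2OC)c(OCc2ccccc2)c1Cc1c(OCC)c(C(=O)CCC)c(O)c(C)c1OC
A8 | alternative 3 | 1,3,5-tris(benzyloxy)-2,4-bis[3,5-dimethoxy-4-methyl-5-(trimethylsilyloxy)penta-2,4-dien-1-yl]benzene (double-bond geometry unspecified) | COC(O[Si](C)(C)C)=C(C)C(OC)=CCc1c(OCc2ccccc2)cc(OCc2ccccc2)c(CC=C(OC)C(C)=C(OC)O[Si](C)(C)C)c1OCc1ccccc1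
A9 | alternative 3 | 1-ethoxyhex-1-yn-3-one | CCCC(=O)C#COCC
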